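- The starting material pairs up into the target, and the cedar and birch runs below supply the readings. At the first cedar reading, starting material 15.0% and target 84.5% add up to 99.5%, so what leaves one share arrives in the other.

| flask | starting material | remark | time |
|---|---|---|---|
| cedar | 0.13 M | run made earlier |  |
| birch | 0.30 M | run made earlier |  |
| flask | 0.20 M |  | 10 h |

| run | time / h | target / % | starting material / % |
|---|---|---|---|
| cedar | 1.00 | 84.5 | 15.0 |
| cedar | 3.00 | 93.9 | 4.7 |
| cedar | 5.00 | 95.6 | 3.2 |
| cedar | 8.00 | 98.1 | 2.1 |
| birch | 0.667 | 89.8 | 10.1 |
| birch | 1.33 | 94.6 | 5.3 |
| birch | 3.00 | 97.1 | 2.3 |
| birch | 8.00 | 99.1 | 1.3 |

(scatter of a reading: 0.5 percentage points)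

- the species that holds most of what was charged as starting material, at 10 h (starting material / target)
- the largest share itself, whichever of these holds it, in percent of the starting material charged

- One reading per run gives a second-order constant: (share left, inverted, less 1) divided by charge and time. Cedar gives 43.6 /M/h and birch 44.5 /M/h, close although [starting material] differs, so the mean reading 44.0 /M/h serves.
- The carried quantity is the half-time, one over the product of that constant and the charge, the moment of the even split. For this flask it is 0.114 h. With n the time counted in half-times, the share left is 1/(1 + n), and n = 1 is the zero of the scale.
- First rung: at 0.114 h the reckoning puts equal shares of both species in this flask.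
- Next rung: at 1.00 h, well past the half-time, the reckoning leaves 10.2% of starting material in this flask. This is the reading to watch.
- Last rung: at 10 h, n for this flask is 88.1, which by the reckoning leaves 1.12% of starting material and 98.9% as target. That rest stands against a scatter of 0.5 percentage points.
- The forecast says target at 98.8%, within 97.9% to 99.4%, “perhaps a little lower if the reaction is slightly reversible”.
- The flask gives target at 98.9%, with starting material at 1.14%.

    2 starting material → target (k = 0.00600 /M/s)

- In this flask at 5.00 h, the half-time count leaves 2.22% of starting material, and the flask holds 2.26% of it. A neighbouring flask is charged with 0.80 M of starting material instead of 0.20 M, its time held. Its half-time shrinks to 0.0284 h, so its n is 352 and the count leaves 0.283% of starting material. At 10.0 h that neighbouring flask holds 99.7% as target and 0.29% as starting material.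

The earlier runs and the new flask were generated by integration for substances that don't exist; the scatter is artificial.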